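**Plan**

- Retrosynthesis: take off five silyl ethers; then cut, in one stroke, the bond from pyran C3 to the chalcone B-ring carbon ortho to its phenol and the O1–C2 bond of the pyran ring. This leaves an aryl iodide that carries the whole chalcone and a 1,3-diaryl allene. The allene goes back to a propargylic alcohol (cut at the carbinol–alkyne bond); the chalcone is cut at Cα=Cβ (aldol).
- Enabling feature: C2–C3–C4 of the pyran ring is a three-carbon unit whose middle carbon carries only the aryl group, with O1 held on ring A ortho to C4. It is the allene of an ortho-allenyl phenol: arylpalladation at the central carbon (C3) and attack of O1 on the allyl terminus C2 build the C–C bond, the ring and the stereocentre together.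
- Forward: ring A becomes an aryl alkyne, is joined to the C2-aryl aldehyde, and the propargylic alcohol is turned into the allene. The iodochalcone is made by aldol condensation and silylated. The cascade joins the halves and closes the pyran ring last; desilylation ends the route. Helpers: one TBS ether (fluoride trigger, lost in the key step) and five TIPS ethers (lost at the end).
- Stereochemistry: C2 (S) is the only stereocentre. A ligand-controlled alkynylzinc addition sets the (S)-carbinol, a stereospecific Mitsunobu/retro-ene sequence stores it as the (aS) allene axis, and the key step writes it back to C2 by axial-to-central transfer. The (E)-enone is the thermodynamic aldol product.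

Key step: step 10

Assumption: the (R)-BINOL hand in step 6 is taken from the accepted facial model for titanium–BINOL alkynylzinc additions; if the carbinol proves to be (R), (S)-BINOL is used and nothing else changes.

**Route**

Step 1
Reactants: 1 2,4-dihydroxybenzaldehyde
Product: 2 2-hydroxy-4-[(triisopropylsilyl)oxy]benzaldehyde
Conditions: TIPSCl (1.05 equiv), imidazole (2.2 equiv), CH2Cl2, 0 °C
Reagents that add atoms: triisopropylsilyl chloride, CC(C)[Si](Cl)(C(C)C)C(C)C
Why: The 4-hydroxyl is the more acidic and unhindered phenol while the 2-hydroxyl is hydrogen-bonded to the aldehyde, so one equivalent of the bulky silyl chloride should silylate O4 selectively (phenol silylation).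

Step 2
Reactants: 2 2-hydroxy-4-[(triisopropylsilyl)oxy]benzaldehyde
Product: 3 2-[(tert-butyldimethylsilyl)oxy]-4-[(triisopropylsilyl)oxy]benzaldehyde
Conditions: TBSCl (1.3 equiv), imidazole, DMAP (cat.), DMF, 23 °C
Reagents that add atoms: tert-butyldimethylsilyl chloride, CC(C)(C)[Si](C)(C)Cl
Why: Phenol silylation of the remaining hydrogen-bonded hydroxyl with the smaller TBS group, which later serves as the only fluoride-labile trigger beside TIPS ethers.

Step 3
Reactants: 3 2-[(tert-butyldimethylsilyl)oxy]-4-[(triisopropylsilyl)oxy]benzaldehyde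
Product: 4 tert-butyl{2-(2,2-dibromoethenyl)-5-[(triisopropylsilyl)oxy]phenoxy}dimethylsilane
Conditions: CBr4 (2 equiv), PPh3 (2 equiv), Zn dust (2 equiv), CH2Cl2, 23 °C
Reagents that add atoms: carbon tetrabromide, BrC(Br)(Br)Br
Why: First stage of the Corey–Fuchs reaction (Ramirez dibromo-olefination), which passes through an ylide and an oxaphosphetane, so no free benzylic alkoxide arises next to the ortho silyl ether and silyl migration is avoided.

Step 4
Reactants: 4 tert-butyl{2-(2,2-dibromoethenyl)-5-[(triisopropylsilyl)oxy]phenoxy}dimethylsilane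
Product: 6 tert-butyl{2-ethynyl-5-[(triisopropylsilyl)oxy]phenoxy}dimethylsilane, via lithium acetylide 5 (not isolated)
Conditions: n-BuLi (2.2 equiv), THF, −78 °C; then H2O
Reagents that add atoms: none
Why: Second stage of the Corey–Fuchs reaction: bromine–lithium exchange, Fritsch–Buttenberg–Wiechell 1,2-shift and deprotonation give the lithium acetylide, which is protonated on quench.

Step 5
Reactants: 7 4-hydroxybenzaldehyde
Product: 8 4-[(triisopropylsilyl)oxy]benzaldehyde
Conditions: TIPSCl (1.2 equiv), imidazole, DMF, 23 °C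
Reagents that add atoms: triisopropylsilyl chloride, CC(C)[Si](Cl)(C(C)C)C(C)C
Why: Standard silylation of an unhindered phenol.

Step 6
Reactants: 6 tert-butyl{2-ethynyl-5-[(triisopropylsilyl)oxy]phenoxy}dimethylsilane; 8 4-[(triisopropylsilyl)oxy]benzaldehyde
Product: 10 (1S)-3-{2-[(tert-butyldimethylsilyl)oxy]-4-[(triisopropylsilyl)oxy]phenyl}-1-{4-[(triisopropylsilyl)oxy]phenyl}prop-2-yn-1-ol, via alkynylzinc 9 (not isolated)
Conditions: 6 (1.5 equiv), Et2Zn (2 equiv), toluene, reflux; then (R)-BINOL (20 mol%), Ti(OiPr)4 (50 mol%), 8, 23 °C; aq. NH4Cl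
Reagents that add atoms: none
Why: Titanium–BINOL-catalysed addition of an alkynylzinc to an aromatic aldehyde is a well-precedented enantioselective carbonyl alkynylation, and the (R)-ligand should direct the alkynyl group to the aldehyde face that gives the (S)-carbinol, the only stereocentre set by a reagent in the route.

Step 7
Reactants: 10 (1S)-3-{2-[(tert-butyldimethylsilyl)oxy]-4-[(triisopropylsilyl)oxy]phenyl}-1-{4-[(triisopropylsilyl)oxy]phenyl}prop-2-yn-1-ol
Product: 13 tert-butyldimethyl{2-[(aS)-3-{4-[(triisopropylsilyl)oxy]phenyl}propa-1,2-dien-1-yl]-5-[(triisopropylsilyl)oxy]phenoxy}silane, via sulfonylhydrazine 11 (not isolated), via diazene 12 (not isolated)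
Conditions: PPh3 (1.5 equiv), DEAD (1.5 equiv), THF, −15 °C; 2-nitrobenzenesulfonylhydrazide (1.5 equiv), −15 °C; then 23 °C, dark
Reagents that add atoms: none
Why: Myers allene synthesis: Mitsunobu displacement by the sulfonylhydrazide with inversion, loss of sulfinic acid and a suprafacial retro-ene loss of dinitrogen deliver hydrogen to the distal alkyne carbon anti to the original C–O bond, so the (S)-carbinol should give the (aS)-allene stereospecifically.

Step 8
Reactants: 14 1-(2,4-dihydroxyphenyl)ethan-1-one; 15 4-hydroxy-3-iodobenzaldehyde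
Product: 16 (E)-1-(2,4-dihydroxyphenyl)-3-(4-hydroxy-3-iodophenyl)prop-2-en-1-one
Conditions: HCl (g), EtOH, 0 to 23 °C
Reagents that add atoms: none
Why: Acid-catalysed Claisen–Schmidt condensation (aldol addition, then dehydration) of the unprotected phenolic partners should give the conjugated enone with the thermodynamic (E)-geometry.

Step 9
Reactants: 16 (E)-1-(2,4-dihydroxyphenyl)-3-(4-hydroxy-3-iodophenyl)prop-2-en-1-one
Product: 17 (E)-1-{2,4-bis[(triisopropylsilyl)oxy]phenyl}-3-{3-iodo-4-[(triisopropylsilyl)oxy]phenyl}prop-2-en-1-one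
Conditions: TIPSOTf (3.6 equiv), 2,6-lutidine (5 equiv), CH2Cl2, 0 to 23 °C
Reagents that add atoms: triisopropylsilyl trifluoromethanesulfonate, CC(C)[Si](OS(=O)(=O)C(F)(F)F)(C(C)C)C(C)C
Why: A silyl triflate with a hindered pyridine base silylates all three phenols, including the hydrogen-bonded one ortho to the ketone, so that no acidic O–H and no competing oxygen nucleophile remain for the key step.

Step 10
Reactants: 13 tert-butyldimethyl{2-[(aS)-3-{4-[(triisopropylsilyl)oxy]phenyl}propa-1,2-dien-1-yl]-5-[(triisopropylsilyl)oxy]phenoxy}silane; 17 (E)-1-{2,4-bis[(triisopropylsilyl)oxy]phenyl}-3-{3-iodo-4-[(triisopropylsilyl)oxy]phenyl}prop-2-en-1-one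
Product: 19 (E)-1-{2,4-bis[(triisopropylsilyl)oxy]phenyl}-3-{4-[(triisopropylsilyl)oxy]-3-[(2S)-7-[(triisopropylsilyl)oxy]-2-{4-[(triisopropylsilyl)oxy]phenyl}-2H-chromen-3-yl]phenyl}prop-2-en-1-one, via ammonium phenoxide 18 (not isolated)
Conditions: 13, TBAF (1.05 equiv), THF, −40 °C; then added slowly to 17 (0.9 equiv), Pd(PPh3)4 (5 mol%), K2CO3 (2 equiv), THF, 50 °C, dark
Reagents that add atoms: none
Why: Proposed new method: oxidative addition of zerovalent palladium into the C–I bond of 17 gives an arylpalladium iodide that carbopalladates the allene of phenoxide 18 across its distal C2=C3 π bond on the face away from ring A, which puts the aryl group on the central carbon (the future C3, the new C–C bond) and gives a 1,2,3-triaryl π-allylpalladium species with no β-hydrogen to lose. The phenoxide oxygen then attacks the allyl terminus that bears the 4-silyloxyphenyl group (the future C2) on the face opposite palladium, closing the pyran ring by a 6-endo allylic etherification and returning zerovalent palladium. The closest known reaction type is the palladium-catalysed coupling–cyclisation of aryl halides with allenes that carry a carboxylic acid, alcohol or amine nucleophile, which is known to pass the axial chirality of a 1,3-disubstituted allene on to the new stereocentre; it has not been shown for an ortho-allenyl phenoxide closing to a 2H-chromene. C2 is controlled by the (aS) axis of 13: syn aryl–palladium addition anti to ring A followed by anti attack of oxygen translates (aS) into (2S), and an anti-oxypalladation/reductive-elimination variant leads to the same sense. The step needs insertion at the distal and not the proximal π bond (secured by the bulky ortho-substituted ring A on the proximal carbon), arylation faster than self-closure of the allenyl phenol (secured by unmasking the oxygen only as its aprotic ammonium phenoxide at low temperature and adding it slowly to preformed arylpalladium), and no competing oxygen nucleophile (secured by silyl protection of every other phenol, above all the one ortho to iodine).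

Step 11
Reactants: 19 (E)-1-{2,4-bis[(triisopropylsilyl)oxy]phenyl}-3-{4-[(triisopropylsilyl)oxy]-3-[(2S)-7-[(triisopropylsilyl)oxy]-2-{4-[(triisopropylsilyl)oxy]phenyl}-2H-chromen-3-yl]phenyl}prop-2-en-1-one
Product: 20 (E)-1-(2,4-dihydroxyphenyl)-3-{4-hydroxy-3-[(2S)-7-hydroxy-2-(4-hydroxyphenyl)-2H-chromen-3-yl]phenyl}prop-2-en-1-one
Conditions: TBAF (6 equiv), AcOH (6 equiv), THF, 0 °C, dark
Reagents that add atoms: none
Why: Fluoride cleaves the five aryl silyl ethers while acetic acid keeps the freed phenols protonated, which should avoid phenoxide-driven quinone-methide opening of the C2–O1 bond and flavanone closure of the 2′-hydroxychalcone, so the C2 configuration is not touched (fluoride desilylation).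

**Compound list**

1 | 2,4-dihydroxybenzaldehyde | O=Cc1ccc(O)cc1O | starting material
2 | 2-hydroxy-4-[(triisopropylsilyl)oxy]benzaldehyde | O=Cc1ccc(O[Si](C(C)C)(C(C)C)C(C)C)cc1O | intermediate
3 | 2-[(tert-butyldimethylsilyl)oxy]-4-[(triisopropylsilyl)oxy]benzaldehyde | O=Cc1ccc(O[Si](C(C)C)(C(C)C)C(C)C)cc1O[Si](C)(C)C(C)(C)C | intermediate
4 | tert-butyl{2-(2,2-dibromoethenyl)-5-[(triisopropylsilyl)oxy]phenoxy}dimethylsilane | BrC(Br)=Cc1ccc(O[Si](C(C)C)(C(C)C)C(C)C)cc1O[Si](C)(C)C(C)(C)C | intermediate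
5 | lithium 2-{2-[(tert-butyldimethylsilyl)oxy]-4-[(triisopropylsilyl)oxy]phenyl}ethyn-1-ide (formed in the flask) | [Li]C#Cc1ccc(O[Si](C(C)C)(C(C)C)C(C)C)cc1O[Si](C)(C)C(C)(C)C | intermediate
6 | tert-butyl{2-ethynyl-5-[(triisopropylsilyl)oxy]phenoxy}dimethylsilane | C#Cc1ccc(O[Si](C(C)C)(C(C)C)C(C)C)cc1O[Si](C)(C)C(C)(C)C | intermediate
7 | 4-hydroxybenzaldehyde | O=Cc1ccc(O)cc1 | starting material
8 | 4-[(triisopropylsilyl)oxy]benzaldehyde | O=Cc1ccc(O[Si](C(C)C)(C(C)C)C(C)C)cc1 | intermediate
9 | ethyl({2-[(tert-butyldimethylsilyl)oxy]-4-[(triisopropylsilyl)oxy]phenyl}ethynyl)zinc (formed in the flask) | CC[Zn]C#Cc1ccc(O[Si](C(C)C)(C(C)C)C(C)C)cc1O[Si](C)(C)C(C)(C)C | intermediate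
10 | (1S)-3-{2-[(tert-butyldimethylsilyl)oxy]-4-[(triisopropylsilyl)oxy]phenyl}-1-{4-[(triisopropylsilyl)oxy]phenyl}prop-2-yn-1-ol | O[C@H](C#Cc1ccc(O[Si](C(C)C)(C(C)C)C(C)C)cc1O[Si](C)(C)C(C)(C)C)c1ccc(O[Si](C(C)C)(C(C)C)C(C)C)cc1 | intermediate
11 | N-[(1R)-3-{2-[(tert-butyldimethylsilyl)oxy]-4-[(triisopropylsilyl)oxy]phenyl}-1-{4-[(triisopropylsilyl)oxy]phenyl}prop-2-yn-1-yl]-2-nitrobenzenesulfonohydrazide, alkylated on the sulfonyl-bearing nitrogen (formed in the flask) | NN([C@@H](C#Cc1ccc(O[Si](C(C)C)(C(C)C)C(C)C)cc1O[Si](C)(C)C(C)(C)C)c1ccc(O[Si](C(C)C)(C(C)C)C(C)C)cc1)S(=O)(=O)c1ccccc1[N+](=O)[O-] | intermediate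
12 | [(1R)-3-{2-[(tert-butyldimethylsilyl)oxy]-4-[(triisopropylsilyl)oxy]phenyl}-1-{4-[(triisopropylsilyl)oxy]phenyl}prop-2-yn-1-yl]diazene (formed in the flask) | N=N[C@@H](C#Cc1ccc(O[Si](C(C)C)(C(C)C)C(C)C)cc1O[Si](C)(C)C(C)(C)C)c1ccc(O[Si](C(C)C)(C(C)C)C(C)C)cc1 | intermediate
13 | tert-butyldimethyl{2-[(aS)-3-{4-[(triisopropylsilyl)oxy]phenyl}propa-1,2-dien-1-yl]-5-[(triisopropylsilyl)oxy]phenoxy}silane | [H]C(c1ccc(O[Si](C(C)C)(C(C)C)C(C)C)cc1O[Si](C)(C)C(C)(C)C)=[C@]=C([H])c1ccc(O[Si](C(C)C)(C(C)C)C(C)C)cc1 | intermediate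
14 | 1-(2,4-dihydroxyphenyl)ethan-1-one | CC(=O)c1ccc(O)cc1O | starting material
15 | 4-hydroxy-3-iodobenzaldehyde | O=Cc1ccc(O)c(I)c1 | starting material
16 | (E)-1-(2,4-dihydroxyphenyl)-3-(4-hydroxy-3-iodophenyl)prop-2-en-1-one | O=C(/C=C/c1ccc(O)c(I)c1)c1ccc(O)cc1O | intermediate
17 | (E)-1-{2,4-bis[(triisopropylsilyl)oxy]phenyl}-3-{3-iodo-4-[(triisopropylsilyl)oxy]phenyl}prop-2-en-1-one | O=C(/C=C/c1ccc(O[Si](C(C)C)(C(C)C)C(C)C)c(I)c1)c1ccc(O[Si](C(C)C)(C(C)C)C(C)C)cc1O[Si](C(C)C)(C(C)C)C(C)C | intermediate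
18 | tetrabutylammonium 2-[(aS)-3-{4-[(triisopropylsilyl)oxy]phenyl}propa-1,2-dien-1-yl]-5-[(triisopropylsilyl)oxy]phenolate (formed in the flask) | [H]C(c1ccc(O[Si](C(C)C)(C(C)C)C(C)C)cc1[O-])=[C@]=C([H])c1ccc(O[Si](C(C)C)(C(C)C)C(C)C)cc1.CCCC[N+](CCCC)(CCCC)CCCC | intermediate
19 | (E)-1-{2,4-bis[(triisopropylsilyl)oxy]phenyl}-3-{4-[(triisopropylsilyl)oxy]-3-[(2S)-7-[(triisopropylsilyl)oxy]-2-{4-[(triisopropylsilyl)oxy]phenyl}-2H-chromen-3-yl]phenyl}prop-2-en-1-one | O=C(/C=C/c1ccc(O[Si](C(C)C)(C(C)C)C(C)C)c(C2=Cc3ccc(O[Si](C(C)C)(C(C)C)C(C)C)cc3O[C@H]2c2ccc(O[Si](C(C)C)(C(C)C)C(C)C)cc2)c1)c1ccc(O[Si](C(C)C)(C(C)C)C(C)C)cc1O[Si](C(C)C)(C(C)C)C(C)C | intermediate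
20 | (E)-1-(2,4-dihydroxyphenyl)-3-{4-hydroxy-3-[(2S)-7-hydroxy-2-(4-hydroxyphenyl)-2H-chromen-3-yl]phenyl}prop-2-en-1-one | O=C(/C=C/c1ccc(O)c(C2=Cc3ccc(O)cc3O[C@H]2c2ccc(O)cc2)c1)c1ccc(O)cc1O | target

**Summary**

Total steps: 11. Longest linear sequence: 8 (steps 1, 2, 3, 4, 6, 7, 10, 11).

Steps most likely to fail:

1. Step 10 (proposed new method). The phenoxide may close by itself before arylpalladation, either after protonation (1,5-hydrogen shift and oxa-6π closure to the unarylated chromene) or by base-driven attack on the central allene carbon. Insertion at the proximal π bond, or palladium-induced racemisation of the allene axis, would invert or erode C2. The fallback uses known chemistry only, sets out from 8 and 17 and comes back at 19. Ethynylmagnesium bromide adds to 8 to give racemic 1-{4-[(triisopropylsilyl)oxy]phenyl}prop-2-yn-1-ol F1, which is acetylated (Ac2O, DMAP, Et3N) to 1-{4-[(triisopropylsilyl)oxy]phenyl}prop-2-yn-1-yl acetate F2. Resorcinol is monosilylated (TIPSCl, imidazole) to 3-[(triisopropylsilyl)oxy]phenol F3. Copper-catalysed enantioselective propargylic etherification of F2 with F3 (CuOTf·½C6H6, the pybox ligand enantiomer that gives the (R)-ether, iPr2NEt, MeOH, −20 °C) should proceed through a copper allenylidene to triisopropyl(3-{[(1R)-1-{4-[(triisopropylsilyl)oxy]phenyl}prop-2-yn-1-yl]oxy}phenoxy)silane F4. Iodocyclisation (I2, NaHCO3, MeNO2, 23 °C), by 6-endo attack of ring A para to its silyloxy group, should give {[(2S)-3-iodo-2-{4-[(triisopropylsilyl)oxy]phenyl}-2H-chromen-7-yl]oxy}triisopropylsilane F5; the stereocentre is untouched and the descriptor changes only through the priority rules. Miyaura borylation of 17 (B2pin2, Pd(dppf)Cl2, KOAc, dioxane, 80 °C) gives (E)-1-{2,4-bis[(triisopropylsilyl)oxy]phenyl}-3-{3-(4,4,5,5-tetramethyl-1,3,2-dioxaborolan-2-yl)-4-[(triisopropylsilyl)oxy]phenyl}prop-2-en-1-one F6. Suzuki–Miyaura coupling of F5 with F6 (Pd(PPh3)4, K3PO4, dioxane/H2O, 60 °C) forms the same C3–aryl bond and gives 19.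

2. Step 7. The doubly activated (benzylic and propargylic) carbinol may ionise under Mitsunobu activation, so that configuration is lost before or instead of clean displacement. The fallback sets out from 10 and comes back at 13. Compound 10 is converted (ClCO2Me, pyridine, 0 °C) into methyl (1S)-3-{2-[(tert-butyldimethylsilyl)oxy]-4-[(triisopropylsilyl)oxy]phenyl}-1-{4-[(triisopropylsilyl)oxy]phenyl}prop-2-yn-1-yl carbonate F7. Palladium-catalysed hydrogenolysis (Pd2(dba)3·CHCl3, PBu3, HCO2NH4, THF, 23 °C) follows: anti SN2′ oxidative addition gives an allenylpalladium, formate supplies hydride, and reductive elimination with retention delivers hydrogen anti to the leaving group. This is the same stereochemical course as step 7 and should give (aS)-13.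

3. Step 8. Acid may promote hydroxyalkylation of the resorcinol ring by the aldehyde and closure of the 2′-hydroxychalcone to the flavanone, which consume material. The fallback sets out from 14 and 15 and comes back at 16. Compound 15 is protected (MOMCl, iPr2NEt, CH2Cl2) as 3-iodo-4-(methoxymethoxy)benzaldehyde F8, and 14 (MOMCl, K2CO3, acetone; only the non-chelated 4-hydroxyl reacts) as 1-[2-hydroxy-4-(methoxymethoxy)phenyl]ethan-1-one F9. Base-mediated Claisen–Schmidt condensation (KOH, EtOH/H2O, 23 °C) gives (E)-1-[2-hydroxy-4-(methoxymethoxy)phenyl]-3-[3-iodo-4-(methoxymethoxy)phenyl]prop-2-en-1-one F10, and acetal cleavage (HCl, MeOH, 50 °C) returns 16.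

Further compounds
F1 | step 10 | 1-{4-[(triisopropylsilyl)oxy]phenyl}prop-2-yn-1-ol (racemic) | C#CC(O)c1ccc(O[Si](C(C)C)(C(C)C)C(C)C)cc1
F2 | step 10 | 1-{4-[(triisopropylsilyl)oxy]phenyl}prop-2-yn-1-yl acetate (racemic) | C#CC(OC(C)=O)c1ccc(O[Si](C(C)C)(C(C)C)C(C)C)cc1
F3 | step 10 | 3-[(triisopropylsilyl)oxy]phenol | Oc1cccc(O[Si](C(C)C)(C(C)C)C(C)C)c1
F4 | step 10 | triisopropyl(3-{[(1R)-1-{4-[(triisopropylsilyl)oxy]phenyl}prop-2-yn-1-yl]oxy}phenoxy)silane | O([C@H](C#C)c1ccc(O[Si](C(C)C)(C(C)C)C(C)C)cc1)c1cccc(O[Si](C(C)C)(C(C)C)C(C)C)c1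
F5 | step 10 | {[(2S)-3-iodo-2-{4-[(triisopropylsilyl)oxy]phenyl}-2H-chromen-7-yl]oxy}triisopropylsilane | IC1=Cc2ccc(O[Si](C(C)C)(C(C)C)C(C)C)cc2O[C@H]1c1ccc(O[Si](C(C)C)(C(C)C)C(C)C)cc1
F6 | step 10 | (E)-1-{2,4-bis[(triisopropylsilyl)oxy]phenyl}-3-{3-(4,4,5,5-tetramethyl-1,3,2-dioxaborolan-2-yl)-4-[(triisopropylsilyl)oxy]phenyl}prop-2-en-1-one | O=C(/C=C/c1ccc(O[Si](C(C)C)(C(C)C)C(C)C)c(B2OC(C)(C)C(C)(C)O2)c1)c1ccc(O[Si](C(C)C)(C(C)C)C(C)C)cc1O[Si](C(C)C)(C(C)C)C(C)C
F7 | step 7 | methyl (1S)-3-{2-[(tert-butyldimethylsilyl)oxy]-4-[(triisopropylsilyl)oxy]phenyl}-1-{4-[(triisopropylsilyl)oxy]phenyl}prop-2-yn-1-yl carbonate | COC(=O)O[C@H](C#Cc1ccc(O[Si](C(C)C)(C(C)C)C(C)C)cc1O[Si](C)(C)C(C)(C)C)c1ccc(O[Si](C(C)C)(C(C)C)C(C)C)cc1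
F8 | step 8 | 3-iodo-4-(methoxymethoxy)benzaldehyde | COCOc1ccc(C=O)cc1I
F9 | step 8 | 1-[2-hydroxy-4-(methoxymethoxy)phenyl]ethan-1-one | COCOc1ccc(C(C)=O)c(O)c1
F10 | step 8 | (E)-1-[2-hydroxy-4-(methoxymethoxy)phenyl]-3-[3-iodo-4-(methoxymethoxy)phenyl]prop-2-en-1-one | COCOc1ccc(/C=C/C(=O)c2ccc(OCOC)cc2O)cc1I
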